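**Retrosynthetic overview**

- The target is traced back to its 5,7-di-O-methyl ether; the last step is a global O-demethylation with no change at carbon.
- Ring B (the pyranone: O1–C2–C3–C4–C4a–C8a) is opened at C2–C3. In the forward sense it is closed by an enantioselective dirhodium-carbenoid 1,6-C–H insertion of an aryl diazomethyl ketone into the O–CH2 group of an achiral octadecyl aryl ether. This one operation builds the only ring to be made and sets the only stereocentre.
- The diazoketone comes from the aryl methyl ketone by diazo transfer. The ketone comes from a chelated phenol and 1-bromooctadecane, and the phenol from phloroacetophenone by nuclear C-methylation and selective O-methylation. Ring A is bought in; ring B is the only ring formed.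
- Enabling feature: O1 sits on C8a, ortho to the acyl carbon C4 on C4a, so the two hydridic (α-oxygen) hydrogens of O1–CH2 lie 1,6 to the carbenoid carbon C3. A 1,5-insertion is impossible because that position is O1, and ring A is fully substituted (C5–C8), so no aromatic C–H or cyclopropanation site competes.

Key step: step 5

Assumption: Rh2(S-PTTL)4 is taken to deliver the (S)-configured C2; the sense of induction is to be checked on a small scale, and Rh2(R-PTTL)4 would be used without other change should it prove opposite.

Step 1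
Reactants: 1 1-(2,4,6-trihydroxyphenyl)ethan-1-one
Product: 2 1-(2,4,6-trihydroxy-3,5-dimethylphenyl)ethan-1-one
Conditions: MeI (2.2 equiv), NaOMe (3 equiv), MeOH, 0 °C → reflux
Reagents that add atoms: iodomethane, CI
Why: Nuclear C-methylation of the ambident phloroglucinol phenoxide (C-alkylation of a polyphenolate) should place methyl groups on the two ring CH positions flanked by hydroxyls, with limited MeI keeping dearomatising gem-dimethylation and O-methylation low.

Step 2
Reactants: 2 1-(2,4,6-trihydroxy-3,5-dimethylphenyl)ethan-1-one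
Product: 3 1-(2-hydroxy-4,6-dimethoxy-3,5-dimethylphenyl)ethan-1-one
Conditions: Me2SO4 (2.1 equiv), K2CO3, acetone, reflux
Reagents that add atoms: dimethyl sulfate, COS(=O)(=O)OC
Why: Williamson O-methylation should take the para hydroxyl and one ortho hydroxyl, while the last ortho hydroxyl, held in a hydrogen bond to the acetyl carbonyl, survives at this stoichiometry.

Step 3
Reactants: 3 1-(2-hydroxy-4,6-dimethoxy-3,5-dimethylphenyl)ethan-1-one, 4 1-bromooctadecane
Product: 5 1-[2,4-dimethoxy-3,5-dimethyl-6-(octadecyloxy)phenyl]ethan-1-one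
Conditions: K2CO3, KI (cat.), DMF, 80 °C
Reagents that add atoms: none
Why: Williamson etherification of the chelated, hindered phenoxide with a primary bromide should proceed under forcing conditions (iodide catalysis, polar aprotic solvent, heat), and no other nucleophilic site remains in 3.

Step 4
Reactants: 5 1-[2,4-dimethoxy-3,5-dimethyl-6-(octadecyloxy)phenyl]ethan-1-one
Product: 7 2-diazo-1-[2,4-dimethoxy-3,5-dimethyl-6-(octadecyloxy)phenyl]ethan-1-one, via trifluoroacetyl diketone 6 (not isolated)
Conditions: LiN(SiMe3)2, THF, −78 °C; CF3CO2CH2CF3; aq. HCl work-up; then 4-acetamidobenzenesulfonyl azide, Et3N, H2O (1 equiv), MeCN, rt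
Reagents that add atoms: 4-acetamidobenzenesulfonyl azide, CC(=O)Nc1ccc(cc1)S(=O)(=O)N=[N+]=[N-] (2,2,2-trifluoroethyl trifluoroacetate, O=C(OCC(F)(F)F)C(F)(F)F, adds the trifluoroacetyl group of 6 only)
Why: Danheiser detrifluoroacetylative diazo transfer, in which the kinetic enolate of the methyl ketone is C-trifluoroacetylated to activate the only enolisable position and Regitz-type diazo transfer to the 1,3-diketone with loss of the N-trifluoroacetyl sulfonamide should give the terminal diazoketone without touching the aryl ethers.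

Step 5
Reactants: 7 2-diazo-1-[2,4-dimethoxy-3,5-dimethyl-6-(octadecyloxy)phenyl]ethan-1-one
Product: 8 (S)-2-heptadecyl-5,7-dimethoxy-6,8-dimethylchroman-4-one
Conditions: Rh2(S-PTTL)4 [dirhodium tetrakis(N-phthaloyl-(S)-tert-leucinate)] (1 mol%), CH2Cl2, 0 °C, slow addition of 7
Reagents that add atoms: none
Why: Rh2(S-PTTL)4 should expel N2 from 7 to give an electrophilic dirhodium carbenoid at C3 that inserts, through a concerted asynchronous three-centre transition state with hydride-transfer character, into one of the two enantiotopic C–H bonds of the O1–CH2 group, forming the C2–C3 bond. The closest known reaction type is the enantioselective intramolecular carbenoid C–H insertion of 2-alkoxyaryl diazoketones to 2-substituted chroman-4-ones under chiral dirhodium tetracarboxylate catalysis. Ring B closes as a six-membered ring by 1,6-C–H insertion, the otherwise preferred 1,5-mode being excluded because that position is the ether oxygen. The new stereocentre C2 is set under catalyst control, the phthalimido walls of the tert-leucinate ligands selecting which enantiotopic hydrogen is presented to the carbenoid, since the substrate is achiral. The step needs site selectivity for the O-bound methylene over the methoxy C–H on the other ortho oxygen, the remote chain methylenes and oxonium-ylide pathways; this should be secured by the greater hydridic character of a secondary α-alkoxy C–H, by the ring size available only to the O-bound carbon, by the absence of a migrating group with Stevens aptitude (ylide formation reverts), and by the fully substituted ring A. Slow addition of 7 at 0 °C should keep carbene dimerisation low and favour enantioselection.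

Step 6
Reactants: 8 (S)-2-heptadecyl-5,7-dimethoxy-6,8-dimethylchroman-4-one
Product: 9 (S)-2-heptadecyl-5,7-dihydroxy-6,8-dimethylchroman-4-one
Conditions: BBr3 (6 equiv), CH2Cl2, −78 °C → rt; then MeOH, H2O (acidic, non-basic work-up)
Reagents that add atoms: none
Why: Lewis-acid ether cleavage with BBr3 should demethylate both aryl methyl ethers by bromide attack on the boron-complexed oxygens (5-OMe assisted by chelation to the C4 carbonyl, 7-OMe twisted out of conjugation by its two ortho methyls), while O1 is deactivated as a vinylogous ester and the non-basic work-up avoids retro-oxa-Michael racemisation at C2.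

**Compound list**

1 | 1-(2,4,6-trihydroxyphenyl)ethan-1-one (phloroacetophenone) | CC(=O)c1c(O)cc(O)cc1O | starting material
2 | 1-(2,4,6-trihydroxy-3,5-dimethylphenyl)ethan-1-one | CC(=O)c1c(O)c(C)c(O)c(C)c1O | intermediate
3 | 1-(2-hydroxy-4,6-dimethoxy-3,5-dimethylphenyl)ethan-1-one | CC(=O)c1c(O)c(C)c(OC)c(C)c1OC | intermediate
4 | 1-bromooctadecane | CCCCCCCCCCCCCCCCCCBr | starting material
5 | 1-[2,4-dimethoxy-3,5-dimethyl-6-(octadecyloxy)phenyl]ethan-1-one | CCCCCCCCCCCCCCCCCCOc1c(C)c(OC)c(C)c(OC)c1C(C)=O | intermediate
6 | 1-[2,4-dimethoxy-3,5-dimethyl-6-(octadecyloxy)phenyl]-4,4,4-trifluorobutane-1,3-dione | CCCCCCCCCCCCCCCCCCOc1c(C)c(OC)c(C)c(OC)c1C(=O)CC(=O)C(F)(F)F | intermediate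
7 | 2-diazo-1-[2,4-dimethoxy-3,5-dimethyl-6-(octadecyloxy)phenyl]ethan-1-one | CCCCCCCCCCCCCCCCCCOc1c(C)c(OC)c(C)c(OC)c1C(=O)C=[N+]=[N-] | intermediate
8 | (S)-2-heptadecyl-5,7-dimethoxy-6,8-dimethylchroman-4-one | CCCCCCCCCCCCCCCCC[C@H]1CC(=O)c2c(OC)c(C)c(OC)c(C)c2O1 | intermediate
9 | (S)-2-heptadecyl-5,7-dihydroxy-6,8-dimethylchroman-4-one | CCCCCCCCCCCCCCCCC[C@H]1CC(=O)c2c(O)c(C)c(O)c(C)c2O1 | target

Total step count: 6
Longest linear sequence: 6 steps (1 → 9)

**Steps most likely to fail**

Step 5. The catalyst may discriminate the enantiotopic C–H bonds poorly, giving low enantiomeric purity. Insertion into the methoxy C–H on the other ortho oxygen, carbene dimerisation, or loss of the chain through oxonium-ylide pathways may also compete. The fallback sets out from 3 and returns at 8; it sets C2 by asymmetric conjugate reduction of a chromone instead. Compound 3 is acylated with octadecanoyl chloride (pyridine, DMAP, CH2Cl2) to 2-acetyl-3,5-dimethoxy-4,6-dimethylphenyl octadecanoate F1. Baker–Venkataraman acyl transfer (KOtBu, THF) should give 1-(2-hydroxy-4,6-dimethoxy-3,5-dimethylphenyl)icosane-1,3-dione F2. Acid cyclodehydration (cat. H2SO4, AcOH, 80 °C) should give 2-heptadecyl-5,7-dimethoxy-6,8-dimethyl-4H-chromen-4-one F3. Copper-hydride asymmetric conjugate reduction of the chromone (Cu(OAc)2·H2O, the DTBM-SEGPHOS enantiomer that delivers hydride to the face giving (S), (EtO)2MeSiH, t-BuOH, toluene, rt) should then give 8.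

Step 6. Configurational purity may be partly lost by reversible opening of ring B (retro-oxa-Michael) under the Lewis acid or on work-up. Bromide may open the O1–C2 bond, or the doubly flanked 7-methoxy group may be cleaved incompletely. The fallback sets out from 2 and returns at 9; it changes the protecting-group plan so that the final unmasking runs at low temperature with BCl3.
- Compound 2 is benzylated at the non-chelated para hydroxyl (BnBr, 1.0 equiv, K2CO3, acetone, rt) to 1-[4-(benzyloxy)-2,6-dihydroxy-3,5-dimethylphenyl]ethan-1-one F4.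
- Mono-methylation (Me2SO4, 1.0 equiv, K2CO3, acetone, reflux) gives 1-[4-(benzyloxy)-2-hydroxy-6-methoxy-3,5-dimethylphenyl]ethan-1-one F5.
- Alkylation with 4 as in step 3 gives 1-[4-(benzyloxy)-2-methoxy-3,5-dimethyl-6-(octadecyloxy)phenyl]ethan-1-one F6.
- Diazo transfer as in step 4 proceeds through 1-[4-(benzyloxy)-2-methoxy-3,5-dimethyl-6-(octadecyloxy)phenyl]-4,4,4-trifluorobutane-1,3-dione F7 (not isolated) to 1-[4-(benzyloxy)-2-methoxy-3,5-dimethyl-6-(octadecyloxy)phenyl]-2-diazoethan-1-one F8.
- C–H insertion as in step 5 gives (S)-7-(benzyloxy)-2-heptadecyl-5-methoxy-6,8-dimethylchroman-4-one F9; the para benzyl ether is out of reach of the carbenoid.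
- BCl3 with pentamethylbenzene as benzyl-cation trap (CH2Cl2, −78 → 0 °C) should remove the benzyl ether and the carbonyl-chelated 5-methoxy group in one operation and give 9 without exposure to BBr3 at room temperature.

Step 4. The enolate may be trifluoroacetylated on oxygen instead of carbon, or diazo transfer may be incomplete, returning the ketone. The fallback sets out from 5 and returns at 7; it builds the diazo group from a bromoketone instead of an activated diketone. Compound 5 is brominated at the acetyl methyl group (CuBr2, EtOAc/CHCl3, reflux; the fully substituted ring cannot be brominated) to 2-bromo-1-[2,4-dimethoxy-3,5-dimethyl-6-(octadecyloxy)phenyl]ethan-1-one F10. Treatment with N,N'-ditosylhydrazine and DBU (THF, 0 °C) should give the N-alkylated hydrazide N-{2-[2,4-dimethoxy-3,5-dimethyl-6-(octadecyloxy)phenyl]-2-oxoethyl}-N,N'-ditosylhydrazine F11 (not isolated), which loses two sulfinate groups to give 7.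

**Further compounds**

F1 | step 5 | 2-acetyl-3,5-dimethoxy-4,6-dimethylphenyl octadecanoate | CCCCCCCCCCCCCCCCCC(=O)Oc1c(C)c(OC)c(C)c(OC)c1C(C)=O
F2 | step 5 | 1-(2-hydroxy-4,6-dimethoxy-3,5-dimethylphenyl)icosane-1,3-dione | CCCCCCCCCCCCCCCCCC(=O)CC(=O)c1c(O)c(C)c(OC)c(C)c1OC
F3 | step 5 | 2-heptadecyl-5,7-dimethoxy-6,8-dimethyl-4H-chromen-4-one | CCCCCCCCCCCCCCCCCC1=CC(=O)c2c(OC)c(C)c(OC)c(C)c2O1
F4 | step 6 | 1-[4-(benzyloxy)-2,6-dihydroxy-3,5-dimethylphenyl]ethan-1-one | CC(=O)c1c(O)c(C)c(OCc2ccccc2)c(C)c1O
F5 | step 6 | 1-[4-(benzyloxy)-2-hydroxy-6-methoxy-3,5-dimethylphenyl]ethan-1-one | CC(=O)c1c(O)c(C)c(OCc2ccccc2)c(C)c1OC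
F6 | step 6 | 1-[4-(benzyloxy)-2-methoxy-3,5-dimethyl-6-(octadecyloxy)phenyl]ethan-1-one | CCCCCCCCCCCCCCCCCCOc1c(C)c(OCc2ccccc2)c(C)c(OC)c1C(C)=O
F7 | step 6 | 1-[4-(benzyloxy)-2-methoxy-3,5-dimethyl-6-(octadecyloxy)phenyl]-4,4,4-trifluorobutane-1,3-dione | CCCCCCCCCCCCCCCCCCOc1c(C)c(OCc2ccccc2)c(C)c(OC)c1C(=O)CC(=O)C(F)(F)F
F8 | step 6 | 1-[4-(benzyloxy)-2-methoxy-3,5-dimethyl-6-(octadecyloxy)phenyl]-2-diazoethan-1-one | CCCCCCCCCCCCCCCCCCOc1c(C)c(OCc2ccccc2)c(C)c(OC)c1C(=O)C=[N+]=[N-]
F9 | step 6 | (S)-7-(benzyloxy)-2-heptadecyl-5-methoxy-6,8-dimethylchroman-4-one | CCCCCCCCCCCCCCCCC[C@H]1CC(=O)c2c(OC)c(C)c(OCc3ccccc3)c(C)c2O1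
F10 | step 4 | 2-bromo-1-[2,4-dimethoxy-3,5-dimethyl-6-(octadecyloxy)phenyl]ethan-1-one | CCCCCCCCCCCCCCCCCCOc1c(C)c(OC)c(C)c(OC)c1C(=O)CBr
F11 | step 4 | N-{2-[2,4-dimethoxy-3,5-dimethyl-6-(octadecyloxy)phenyl]-2-oxoethyl}-N,N'-ditosylhydrazine | CCCCCCCCCCCCCCCCCCOc1c(C)c(OC)c(C)c(OC)c1C(=O)CN(NS(=O)(=O)c1ccc(C)cc1)S(=O)(=O)c1ccc(C)cc1
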